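The readings come from a simulation for substances that don't exist; scatter was added.

| setting | theta | gamma | flask |
|---|---|---|---|
| starting material | 0.025 M | 0.038 M | 0.050 M |
| enzyme | 5 µM | 5 µM | 5.0 µM |
| remark | run made earlier | run made earlier |  |
| time |  |  | 15 d |

| run | time / d | target / % |
|---|---|---|
| theta | 0.250 | 58.2 |
| theta | 0.417 | 76.4 |
| theta | 0.833 | 65.2 |
| theta | 1.67 | 35.8 |
| theta | 2.50 | 19.8 |
| theta | 5.00 | 3.6 |
| theta | 10.0 | 0.1 |
| gamma | 0.250 | 41.1 |
| gamma | 0.417 | 56.9 |
| gamma | 0.833 | 67.5 |
| gamma | 1.67 | 38.2 |
| gamma | 2.50 | 23.5 |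
| gamma | 5.00 | 3.3 |
| gamma | 10.0 | 0 |

(readings scatter by 0.5 percentage points)

- time up to 15 d at which target stands highest
- the amount of target, in percent of the starting material charged, at that time

We begin with two constants that can be read from the runs, and afterwards we test whether they are enough. From 1.67 d to 5.00 d, the target in the theta and gamma runs falls at first order, on average with

k = 0.713 d⁻¹

Up to 0.250 d, theta makes target at 0.0582 M d⁻¹ and gamma at 0.0625 M d⁻¹. A charge 1.52 times larger raises the rate by a factor of 1.07, so these charges lie above the concentration at which the order changes, and the rate is nearly zero order: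

V = 0.0603 M d⁻¹

For the flask,

D = k[starting material]/V = 0.591

We call D the fill number: the time the enzyme needs for the charge at rate V, here 0.829 d, counted in lifetimes of the target. At steady rate, the target peaks at (1 − e^−D)/D of the charge when the charge is used up:

theta 86.6%, gamma 80.6%, flask 75.5%

One number is not enough. The highest readings, 76.4% and 67.5%, reach 88.2% and 83.8% of these yields, a share that shrinks as D grows. Continuing that line in D, we expect 60.2% near 0.829 d.

The forecast gave 53% at 0.9 d, “limited by enzyme death”, a yield below ours.

The flask gives 59.9% at 0.928 d.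

    starting material + enzyme → target + enzyme, rate k1*[starting material]*[enzyme]/(1 + ([starting material]/Km1)) (2.60 mM, k = 76.0 M⁻¹ s⁻¹)
    enzyme → spent catalyst (k = 1.30 × 10⁻⁵ s⁻¹)
    target → over-reaction product (k = 8.20 × 10⁻⁶ s⁻¹)

At that time, 35.2% of its catalyst is enzyme and 64.8% is spent catalyst. The flask reaches 79.3% of its steady-rate yield. The neighbour flask charged with 0.085 M has D = 1.00 and a steady-rate yield of 63.1%, and it reaches 38.8%.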